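I follow the larch flask by its first product and leave substrate aside: substrate reads 67.9% at 80.0 min and 69.1% at 90.0 min, within a few scatters of each other.

in all of them: substrate 0.050 M
- larch: coupling partner 0.50 equiv; the very flask that is asked about, followed so far
- alder: coupling partner 1 equiv; run made earlier
- flask: coupling partner 0.500 equiv; time 8.0 h

- larch (time / min: first product / %, substrate / %): 6.00: 7.8, 92.2; 20.0: 16.1, 80.8; 30.0: 20.7, 75.9; 50.0: 23.6, 71.9; 80.0: 23.8, 67.9; 90.0: 23.4, 69.1
- alder (time / h: first product / %, substrate / %): 0.667: 31.5, 55.9; 1.00: 29.8, 51.4; 2.00: 20.9, 50.7; 3.00: 15.9, 51.1; 5.00: 11.0, 50.9; 8.00: 6.5, 47.8

(scatter of a reading: 0.5 percentage points)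

* equivalents of coupling partner to substrate, everything else as given, that leave most first product at 8.0 h
* the amount of first product then, in percent of the substrate charged
* the amount of first product with the amounts as given

- on the list of suspects stand: substrate + coupling partner -> other mono adduct + released group; coupling partner + other mono adduct -> double product + released group; substrate + coupling partner <-> first product + released group; coupling partner + first product -> double product + released group

The curve starts steeply, with 7.8% of first product at 6.00 min, and bends into a knee near 23.8% at 80.0 min. I read the stall as a pre-equilibrium. At 90.0 min the missing 7.50% counts as double product, so 11.6% of coupling partner remains, in substrate's percent. First product stands to it in the ratio 2.02, which I take as held.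

After the knee, first product meets coupling partner in a second-order drain, so I plot its reciprocal, as a fraction of the substrate charged, against time. In the alder flask the two stand about equal at 2.00 h, and the reciprocal climbs 1.77 h⁻¹. With a held ratio, I reckon the larch climb as the alder climb times two over one plus that ratio. This is the drain clock, the hourly climb of the reciprocal of first product:

drain clock = 1.17 h⁻¹

I take it to scale with substrate concentration at fixed equivalents. From 90.0 min to 8.0 h it carries first product down to

8.41%

The forecast, from “a fast reversible first step”, gives 10.7%, more than my figure, and 12% at 0.3 equiv.

The flask gives 10.0%, and 11.2% at 0.297 equiv.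

    substrate + coupling partner → other mono adduct + released group (k = 0.0240 M⁻¹ min⁻¹)
    coupling partner + other mono adduct → double product + released group (k = 0.00740 M⁻¹ min⁻¹)
    substrate + coupling partner ⇌ first product + released group (K = 1.10, k = 0.550 M⁻¹ min⁻¹)
    coupling partner + first product → double product + released group (k = 0.360 M⁻¹ min⁻¹)

The flask ends there through the way back and the drain together: the run without the way back gives 34.1%, the run without the drain 29.1%. Between 4.00 h and 8.00 h the flask's clock reads 0.934 h⁻¹ against my 1.17 h⁻¹. For the neighbour flask with 0.013 M of substrate, a quarter of the concentration, I scale the clock and start it from the larch knee, which gives 20.2%, and that neighbour flask stands at 21.6%.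

The earlier runs and the new flask stem from a simulated flask for substances that don't exist.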